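## The problem

The target is all-E (3S,5R,6S,3'R)-7',8'-didehydro-5,6-dihydro-β,β-carotene-3,5,6,3'-tetrol. Carotenoid numbering is used throughout: ring T is C1–C6 (the triol ring), the chain runs C7–C15 and C15'–C7', and ring A is C1'–C6' (the acetylenic ring).

- The chain has eight E double bonds and the C7'≡C8' triple bond, and it joins two different end groups, so it cannot be made by a symmetric double coupling.
- Ring A has one stereocentre (C3') and a tetrasubstituted C5'=C6' bond conjugated to the alkyne.
- Ring T has three stereocentres. C5 and C6 are adjacent tertiary carbinols, cis to each other and both trans to the C3 hydroxyl. C6 also carries the polyene and sits next to the quaternary C1.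
- The two rings are separated by the whole chain, so each needs its own source of absolute configuration. Within ring T, C3 is 1,3 to C5 and has no contact with a reagent at C5/C6, because both faces there are screened by a C1 methyl.
- The tertiary allylic C6–OH ionises under acid (dehydration, 5,8-furanoid formation). The polyene is sensitive to light, oxygen and iodine, and the 9'-double bond next to the alkyne stereomutates easily. β-Hydroxy ketone intermediates can eliminate or undergo retro-aldol cleavage.
- The enabling feature: with the second C1 methyl and the C5 hydroxyl removed, ring T has a mirror plane through C3 and C6. C1 and C5 each carry one methyl, C3 carries oxygen para to C6, and C6 carries OH and the chain. This is the substitution pattern of 4-methoxy-2,6-dimethylphenol. The derived 4-alkynyl-4-hydroxy-3,5-dimethylcyclohexa-2,5-dienone is flat and achiral, C1 and C5 are its enantiotopic β-carbons, and its C6–OH lies on the mirror plane one atom from each of them. That same OH is propargylic to C7≡C8.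

## Retrosynthesis

**29 ⇒ 27 + 16 (C11=C12, Wittig).** This cut places the triol half as the aldehyde 16 and the acetylenic half as the C25 phosphonium salt 27. The neighbouring cut at C11'=C12' as the last bond would need the triol half as a phosphonium salt, and making that salt requires acid that ionises C6–OH. A central C15=C15' cut would need two C20 pieces, each longer to make. The forward reaction must tolerate four free hydroxyls, so no protecting group remains on the C40 stage.

**27 ⇒ 22 + 23 (C11'=C12', Wittig; then CHO → CH2PPh3+ through 25 and 26).** The C10 dialdehyde 23 is a catalogue compound and reacts once when used in excess. All acid chemistry is confined to this half, which has no tertiary alcohol.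

**22 ⇒ 20 + 3 (C6'–C7', Sonogashira), 20 ⇐ 18 ⇐ 17.** The alternative, acetylide addition to ketone 18 followed by dehydration, needs a regioselective elimination. The enol triflate 20 avoids this because C1' is quaternary, so ketone 18 can enolise in one direction only. The C5' stereocentre of 17 is erased and only C3' is carried on.

**16 ⇒ 15 ⇒ 14 ⇒ 13 (C7=C8 from C7≡C8).** The alkyne allows C6 to be built by carbonyl addition at an achiral stage. The C6 hydroxyl then returns the E-alkene by directed trans-hydroalumination. The ring A alkyne of the other half is never exposed to this reagent.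

**13 ⇒ 12 (C3–H).** The C3 carbinol comes from a ketone, with hydride delivered by the axial C5–OH to give the 1,3-trans relation. A free ketone at C3 is exactly what the dienone route provides.

**12 ⇒ 11 ⇒ 9 (boron removal; C1–CH3).** The second C1 methyl comes from conjugate addition to the remaining enone arm of 9. No stereocentre is created, so this hindered step carries no selectivity demand.

**9 ⇒ 7 (key step; C5–O bond through a boron tether).** The achiral dienone 7 is much simpler than 9, which holds both tertiary carbinol stereocentres with cis relation and absolute configuration. The tether atom is not in the target and is removed in step 6.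

**7 ⇒ 2 + 4 (C6–C7), 2 ⇐ 1, 4 ⇐ 3.** Acetylide addition to the quinone monoketal 2, made by dearomatising phenol 1, gives ring T's carbons, less one C1 methyl, and the C7–C11 chain carbons in three operations.

## Roads not taken

**Alternative 1:** The most obvious plan is C15 + C10 + C15 by two Wittig reactions, with both end groups from 17 and the triol ring made by OsO4 cis-dihydroxylation of the C5=C6 bond of enyne 21, giving diol A1.
- The tetrasubstituted C5=C6 bond has a C1 methyl on each face. The only face-differentiating element is the C3 silyloxy group, which is remote.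
- In the half-chair with C3–O equatorial, the pseudoaxial C1 methyl blocks the face anti to that oxygen. The reagent is therefore steered toward the all-cis isomer A2.
- A hydroxyl-directed variant (free 3-OH, OsO4/TMEDA) gives A2 by design.
- The chosen plan fixes the 5,6-cis relation by a ring and the 3,5-trans relation by intramolecular hydride delivery.

**Alternative 2:** Trace the diol to the 5,6-epoxide A3 (from Ti(O-i-Pr)4/tartrate epoxidation of a ring allylic alcohol, or from a peracid) and open it with water.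
- Anti opening, or ionisation at the allylic C6, gives the trans-diol A4, the C6 epimer of the required end group, along with 5,8-furanoid products.
- The cis-diol would need retention at both carbons, which this reaction cannot give. The route would also be longer.

**Alternative 3:** A two-directional use of the C2-symmetric C22 heptaene-diyne A5 (from 23 and two enynyl ylides): Sonogashira coupling with 20 at one end, acetylide addition to the α-hydroxy ketone A6 at the other, then the same OH-directed reduction.
- Differentiating the two ends of A5 is statistical.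
- A6 needs C5 set relative to C3 by enolate hydroxylation, again under the remote C3 group only.
- The acetylide must then add to a carbonyl between two fully substituted carbons, with face control left to chelation.
- The whole polyene would be carried as a lithium acetylide.
- The chosen plan settles C5 and C6 before any polyene exists.

Key step: step 4

Assumption: (4R,6R)-actinol 17 is taken as a purchasable single-enantiomer building block; 1, 3 and 23 are catalogue compounds.

## Route

Step 1
Reactants: 1 4-methoxy-2,6-dimethylphenol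
Product: 2 4,4-dimethoxy-2,6-dimethylcyclohexa-2,5-dien-1-one
Conditions: PhI(OAc)2, MeOH, 0 °C to rt
Reagents that add atoms: methanol, CO
Why: Oxidative dearomatisation of a p-methoxyphenol to the quinone monoketal; methanol enters para at the methoxy-bearing carbon, so the carbonyl stays between the two methyl-bearing carbons.

Step 2
Reactants: 3 (2E)-3-methylpent-2-en-4-yn-1-ol
Product: 4 tert-butyldimethyl{[(2E)-3-methylpent-2-en-4-yn-1-yl]oxy}silane
Conditions: t-BuMe2SiCl, imidazole, DMF, 0 °C to rt
Reagents that add atoms: tert-butylchlorodimethylsilane, CC(C)(C)[Si](C)(C)Cl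
Why: Standard silylation of a primary alcohol; the ether keeps the C11 oxygen off boron, copper and aluminium in steps 4, 5 and 8 and leaves the C6 hydroxyl as the only director in step 8.

Step 3
Reactants: 4 silyl ether of the enynol; 2 quinone monoketal
Product: 7 4-hydroxy-3,5-dimethyl-4-[(3E)-5-(tert-butyldimethylsilyloxy)-3-methylpent-3-en-1-ynyl]cyclohexa-2,5-dien-1-one, via lithium acetylide 5 (not isolated), via ketal carbinol 6 (not isolated)
Conditions: n-BuLi, THF, −78 °C; add 2, −78 to −20 °C; then 5% aq. oxalic acid, THF, 0 °C to rt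
Reagents that add atoms: water, O
Why: 1,2-Addition of a lithium acetylide to a quinone monoketal carbonyl and mild hydrolysis of the dimethyl ketal is the standard entry to 4-alkynyl p-quinols; 7 is achiral (mirror plane through C3 and C6), so no stereocentre is set.

Step 4
Reactants: 7 p-quinol
Product: 9 (3aR,7aR)-3a,7-dimethyl-2-phenyl-7a-[(3E)-5-(tert-butyldimethylsilyloxy)-3-methylpent-3-en-1-ynyl]-3a,4-dihydro-1,3,2-benzodioxaborol-5(7aH)-one, via boronic hemiester 8 (not isolated)
Conditions: PhB(OH)2 (1.2 equiv), N-[3,5-bis(trifluoromethyl)phenyl]thiourea of 9-amino-9-deoxy-epi-quinine or 9-amino-9-deoxy-epi-quinidine (15 mol %; the pseudo-enantiomer that furnishes 3aR,7aR), 4 Å molecular sieves, toluene, 25–40 °C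
Reagents that add atoms: phenylboronic acid, OB(O)c1ccccc1
Why: Proposed new method: the tertiary C6–OH condenses with PhB(OH)2 to hemiester 8, the quinuclidine nitrogen of the catalyst binds the B–OH and makes its oxygen nucleophilic while the thiourea hydrogen-bonds the dienone carbonyl, and the boron-bound oxygen adds to the β-carbon C5 of one enone arm before the enol is protonated at C4. The closest known reaction types are the amine–thiourea-catalysed boronic-hemiester oxa-Michael addition of γ-hydroxy enones, which gives syn-1,2-diol boronates, and the acid-catalysed acetal/oxa-Michael desymmetrisation of p-quinols; neither has been shown on a β-methyl dienone or a tertiary-alcohol hemiester, hence the label. The dioxaborolane closes 5-exo-trig (ring O–B–O–C5–C6, the attacked C5=C4 bond exocyclic to it). C5 is set cis to the C6 oxygen by the tether, since a five-membered ring fused to the cyclohexenone can only be cis. The absolute configuration of C5, and of C6, which becomes stereogenic in the same event, follows from which enantiotopic arm (C5 or C1) the catalyst-bound boronate attacks; the two pseudo-enantiomers of the catalyst give opposite arms, and the antipode leading to 9 is fixed by correlation at 13. The β-methyl group makes the enone a poorer acceptor, but the addition is intramolecular and the product, a pinacol-type boronate of a ditertiary cis-diol, is a thermodynamic sink against retro-addition. The step needs enantiotopic-group selectivity (catalyst), cis selectivity (ring size) and mono-addition (boron has no second hydroxyl left for the other arm).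

Step 5
Reactants: 9 boronate enone
Product: 11 (3aR,7aR)-3a,7,7-trimethyl-2-phenyl-7a-[(3E)-5-(tert-butyldimethylsilyloxy)-3-methylpent-3-en-1-ynyl]-3a,6,7,7a-tetrahydro-1,3,2-benzodioxaborol-5(4H)-one, via trimethylsilyl enol ether 10 (not isolated)
Conditions: Me2CuLi (from MeLi and CuI, 3 equiv), Me3SiCl, THF, −78 to −30 °C; aq. NH4Cl/NH3; then 10% aq. citric acid, THF, 0 °C
Reagents that add atoms: lithium dimethylcuprate (made in the flask from MeLi and CuI), [Li+].C[Cu-]C
Why: Silyl-chloride-accelerated conjugate addition of a Gilman cuprate to a β,β-disubstituted cyclohexenone; C1 becomes CMe2, so no stereocentre arises and the face of attack is irrelevant, and the enolate forms on the C2 side away from the C5 oxygen, so β-elimination is not set up.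

Step 6
Reactants: 11 boronate ketone
Product: 12 (3R,4R)-3,4-dihydroxy-3,5,5-trimethyl-4-[(3E)-5-(tert-butyldimethylsilyloxy)-3-methylpent-3-en-1-ynyl]cyclohexan-1-one
Conditions: NaBO3·4H2O, THF/H2O 1:1, 0 °C to rt
Reagents that add atoms: none
Why: Oxidative cleavage of the B–phenyl bond and hydrolysis of the resulting borate, the near-neutral work-up used for boron aldolates that β-hydroxy ketones survive; the C5–O and C6–O bonds are not broken, so both configurations are retained.

Step 7
Reactants: 12 dihydroxy ketone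
Product: 13 (1R,2R,4S)-2,6,6-trimethyl-1-[(3E)-5-(tert-butyldimethylsilyloxy)-3-methylpent-3-en-1-ynyl]cyclohexane-1,2,4-triol
Conditions: Me4NBH(OAc)3, MeCN/AcOH 1:1, −30 to 0 °C
Reagents that add atoms: none
Why: Evans–Saksena hydroxyl-directed reduction: in the preferred chair the C5 hydroxyl is axial, exchanges onto boron and delivers hydride to the same face of the C3 carbonyl through a six-membered transition state, giving the 3,5-trans diol (the equatorial C3 alcohol); the reagent does not reduce ketones without this activation.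

Step 8
Reactants: 13 alkynyl triol
Product: 14 (1S,2R,4S)-2,6,6-trimethyl-1-[(1E,3E)-5-(tert-butyldimethylsilyloxy)-3-methylpenta-1,3-dienyl]cyclohexane-1,2,4-triol
Conditions: NaAlH2(OCH2CH2OMe)2 (5 equiv), THF, 0 °C to rt; aq. potassium sodium tartrate
Reagents that add atoms: none
Why: trans-Hydroalumination of a propargylic alcohol: the C6 alkoxide delivers hydride to C7 with aluminium at C8, and protonolysis gives only the E C7=C8 bond; the reaction type is well established for 1-alkynyl-2,6,6-trimethylcyclohexan-1-ols carrying this enyne chain.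

Step 9
Reactants: 14 silyl ether
Product: 15 (1S,2R,4S)-1-[(1E,3E)-5-hydroxy-3-methylpenta-1,3-dienyl]-2,6,6-trimethylcyclohexane-1,2,4-triol
Conditions: Bu4NF, THF, 0 °C to rt
Reagents that add atoms: none
Why: Fluoride cleavage of the primary silyl ether without acid, so the tertiary allylic C6 alcohol is not ionised.

Step 10
Reactants: 15 tetraol
Product: 16 (2E,4E)-3-methyl-5-[(1S,2R,4S)-1,2,4-trihydroxy-2,6,6-trimethylcyclohexyl]penta-2,4-dienal
Conditions: MnO2 (activated), EtOAc, rt, dark
Reagents that add atoms: none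
Why: MnO2 oxidises only the primary dienylic alcohol; the C3 alcohol is not allylic and the tertiary alcohols cannot be oxidised.

Step 11
Reactants: 17 (4R,6R)-4-hydroxy-2,2,6-trimethylcyclohexan-1-one
Product: 18 (4R,6R)-2,2,6-trimethyl-4-(triethylsilyloxy)cyclohexan-1-one
Conditions: Et3SiCl, imidazole, CH2Cl2, 0 °C
Reagents that add atoms: chlorotriethylsilane, CC[Si](Cl)(CC)CC
Why: Silylation of the secondary alcohol; the triethylsilyl group survives enolate and palladium chemistry and is labile enough to be lost in step 14.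

Step 12
Reactants: 18 silyloxy ketone
Product: 20 (4R)-2,6,6-trimethyl-4-(triethylsilyloxy)cyclohex-1-en-1-yl trifluoromethanesulfonate, via potassium enolate 19 (not isolated)
Conditions: KN(SiMe3)2, THF, −78 to 0 °C; PhNTf2, −78 to 0 °C
Reagents that add atoms: N-phenylbis(trifluoromethanesulfonimide), O=S(=O)(N(c1ccccc1)S(=O)(=O)C(F)(F)F)C(F)(F)F
Why: Enol triflate formation; the other α-carbon is quaternary, so only one enolate and one tetrasubstituted triflate can form, the methyl-bearing stereocentre of 17 is erased and the silyloxy carbon is untouched.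

Step 13
Reactants: 20 enol triflate; 3 (2E)-3-methylpent-2-en-4-yn-1-ol
Product: 21 (2E)-3-methyl-5-[(4R)-2,6,6-trimethyl-4-(triethylsilyloxy)cyclohex-1-en-1-yl]pent-2-en-4-yn-1-ol
Conditions: Pd(PPh3)4 (5 mol %), CuI (10 mol %), i-Pr2NH, DMF, 25–45 °C
Reagents that add atoms: none
Why: Sonogashira coupling of an enol triflate with a terminal alkyne forms the C6'–C7' bond and the complete ring A enyne in one step; the E geometry at C9'=C10' comes from 3 and is not touched.

Step 14
Reactants: 21 enynol
Product: 22 {(2E)-5-[(4R)-4-hydroxy-2,6,6-trimethylcyclohex-1-en-1-yl]-3-methylpent-2-en-4-yn-1-yl}triphenylphosphonium bromide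
Conditions: PPh3·HBr (1.2 equiv), MeOH, rt
Reagents that add atoms: triphenylphosphine hydrobromide, Br.c1ccc(cc1)P(c1ccccc1)c1ccccc1
Why: Allylic alcohol to phosphonium salt through the delocalised cation, captured by PPh3 at the primary terminus; the acidic methanol also cleaves the triethylsilyl ether, and ring A has no acid-labile tertiary alcohol.

Step 15
Reactants: 22 C15 phosphonium salt; 23 (2E,4E,6E)-2,7-dimethylocta-2,4,6-trienedial
Product: 25 (2E,4E,6E,8E,10E)-13-[(4R)-4-hydroxy-2,6,6-trimethylcyclohex-1-en-1-yl]-2,7,11-trimethyltrideca-2,4,6,8,10-pentaen-12-ynal, via ylide 24 (not isolated)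
Conditions: NaOMe, MeOH/CH2Cl2, 0 °C to rt; 23 in excess (2.5 equiv), 22 added slowly; dark
Reagents that add atoms: none
Why: Wittig olefination; the dialdehyde in excess reacts once because the product polyenal is the weaker electrophile, and Z isomer at the new C11'=C12' bond should convert to E on gentle warming or be removed on crystallisation.

Step 16
Reactants: 25 C25 aldehyde
Product: 26 (2E,4E,6E,8E,10E)-13-[(4R)-4-hydroxy-2,6,6-trimethylcyclohex-1-en-1-yl]-2,7,11-trimethyltrideca-2,4,6,8,10-pentaen-12-yn-1-ol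
Conditions: NaBH4, EtOH/CH2Cl2, 0 °C, dark
Reagents that add atoms: none
Why: 1,2-Reduction of a polyenal by borohydride; no other reducible group is present.

Step 17
Reactants: 26 C25 alcohol
Product: 27 {(2E,4E,6E,8E,10E)-13-[(4R)-4-hydroxy-2,6,6-trimethylcyclohex-1-en-1-yl]-2,7,11-trimethyltrideca-2,4,6,8,10-pentaen-12-yn-1-yl}triphenylphosphonium bromide
Conditions: PPh3·HBr, MeOH/CH2Cl2, 0 °C to rt, dark
Reagents that add atoms: triphenylphosphine hydrobromide, Br.c1ccc(cc1)P(c1ccccc1)c1ccccc1
Why: As step 14; the polyenyl cation is captured by PPh3 at the terminal carbon C12 to give the conjugated salt.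

Step 18
Reactants: 27 C25 phosphonium salt; 16 triol dienal
Product: 29 all-E (3S,5R,6S,3'R)-7',8'-didehydro-5,6-dihydro-β,β-carotene-3,5,6,3'-tetrol, via ylide 28 (not isolated)
Conditions: NaOMe, MeOH/CH2Cl2, −10 °C to rt, argon, dark; then EtOAc/heptane, 60 °C, crystallisation
Reagents that add atoms: none
Why: Wittig olefination forms C11=C12 under mild base that the four free hydroxyls tolerate; the hindered 11Z isomer should convert thermally to all-E, and no protecting group remains to be removed.

## Compound list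

1 | 4-methoxy-2,6-dimethylphenol | COc1cc(C)c(O)c(C)c1 | starting material
2 | 4,4-dimethoxy-2,6-dimethylcyclohexa-2,5-dien-1-one | COC1(OC)C=C(C)C(=O)C(C)=C1 | intermediate
3 | (2E)-3-methylpent-2-en-4-yn-1-ol | C#C/C(C)=C/CO | starting material
4 | tert-butyldimethyl{[(2E)-3-methylpent-2-en-4-yn-1-yl]oxy}silane | C#C/C(C)=C/CO[Si](C)(C)C(C)(C)C | intermediate
5 | lithium acetylide of 4 | [Li]C#C/C(C)=C/CO[Si](C)(C)C(C)(C)C | intermediate (not isolated)
6 | 1-[(3E)-5-(tert-butyldimethylsilyloxy)-3-methylpent-3-en-1-ynyl]-4,4-dimethoxy-2,6-dimethylcyclohexa-2,5-dien-1-ol | COC1(OC)C=C(C)C(O)(C#C/C(C)=C/CO[Si](C)(C)C(C)(C)C)C(C)=C1 | intermediate (not isolated)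
7 | 4-hydroxy-3,5-dimethyl-4-[(3E)-5-(tert-butyldimethylsilyloxy)-3-methylpent-3-en-1-ynyl]cyclohexa-2,5-dien-1-one | CC1=CC(=O)C=C(C)C1(O)C#C/C(C)=C/CO[Si](C)(C)C(C)(C)C | intermediate
8 | hydrogen phenylboronate (hemiester) of 7 at the tertiary oxygen | CC1=CC(=O)C=C(C)C1(OB(O)c2ccccc2)C#C/C(C)=C/CO[Si](C)(C)C(C)(C)C | intermediate (not isolated)
9 | (3aR,7aR)-3a,7-dimethyl-2-phenyl-7a-[(3E)-5-(tert-butyldimethylsilyloxy)-3-methylpent-3-en-1-ynyl]-3a,4-dihydro-1,3,2-benzodioxaborol-5(7aH)-one | CC(C)(C)[Si](C)(C)OC/C=C(C)/C#C[C@]1(OB2c3ccccc3)C(C)=CC(=O)C[C@@]1(C)O2 | intermediate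
10 | trimethylsilyl enol ether of 11 (C2=C3 enol ether, carotenoid numbering) | CC(C)(C)[Si](C)(C)OC/C=C(C)/C#C[C@]1(OB2c3ccccc3)C(C)(C)C=C(O[Si](C)(C)C)C[C@@]1(C)O2 | intermediate (not isolated)
11 | (3aR,7aR)-3a,7,7-trimethyl-2-phenyl-7a-[(3E)-5-(tert-butyldimethylsilyloxy)-3-methylpent-3-en-1-ynyl]-3a,6,7,7a-tetrahydro-1,3,2-benzodioxaborol-5(4H)-one | CC(C)(C)[Si](C)(C)OC/C=C(C)/C#C[C@]1(OB2c3ccccc3)C(C)(C)CC(=O)C[C@@]1(C)O2 | intermediate
12 | (3R,4R)-3,4-dihydroxy-3,5,5-trimethyl-4-[(3E)-5-(tert-butyldimethylsilyloxy)-3-methylpent-3-en-1-ynyl]cyclohexan-1-one | CC(C)(C)[Si](C)(C)OC/C=C(C)/C#C[C@]1(O)C(C)(C)CC(=O)C[C@@]1(C)O | intermediate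
13 | (1R,2R,4S)-2,6,6-trimethyl-1-[(3E)-5-(tert-butyldimethylsilyloxy)-3-methylpent-3-en-1-ynyl]cyclohexane-1,2,4-triol | CC(C)(C)[Si](C)(C)OC/C=C(C)/C#C[C@]1(O)C(C)(C)C[C@H](O)C[C@@]1(C)O | intermediate
14 | (1S,2R,4S)-2,6,6-trimethyl-1-[(1E,3E)-5-(tert-butyldimethylsilyloxy)-3-methylpenta-1,3-dienyl]cyclohexane-1,2,4-triol | CC(C)(C)[Si](C)(C)OC/C=C(C)/C=C/[C@]1(O)C(C)(C)C[C@H](O)C[C@@]1(C)O | intermediate
15 | (1S,2R,4S)-1-[(1E,3E)-5-hydroxy-3-methylpenta-1,3-dienyl]-2,6,6-trimethylcyclohexane-1,2,4-triol | OC/C=C(C)/C=C/[C@]1(O)C(C)(C)C[C@H](O)C[C@@]1(C)O | intermediate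
16 | (2E,4E)-3-methyl-5-[(1S,2R,4S)-1,2,4-trihydroxy-2,6,6-trimethylcyclohexyl]penta-2,4-dienal | O=C/C=C(C)/C=C/[C@]1(O)C(C)(C)C[C@H](O)C[C@@]1(C)O | intermediate
17 | (4R,6R)-4-hydroxy-2,2,6-trimethylcyclohexan-1-one | CC1(C)C[C@H](O)C[C@@H](C)C1=O | starting material
18 | (4R,6R)-2,2,6-trimethyl-4-(triethylsilyloxy)cyclohexan-1-one | CC1(C)C[C@H](O[Si](CC)(CC)CC)C[C@@H](C)C1=O | intermediate
19 | potassium enolate of 18 | CC1=C([O-])C(C)(C)C[C@H](O[Si](CC)(CC)CC)C1.[K+] | intermediate (not isolated)
20 | (4R)-2,6,6-trimethyl-4-(triethylsilyloxy)cyclohex-1-en-1-yl trifluoromethanesulfonate | CC1=C(OS(=O)(=O)C(F)(F)F)C(C)(C)C[C@H](O[Si](CC)(CC)CC)C1 | intermediate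
21 | (2E)-3-methyl-5-[(4R)-2,6,6-trimethyl-4-(triethylsilyloxy)cyclohex-1-en-1-yl]pent-2-en-4-yn-1-ol | CC1=C(C#C/C(C)=C/CO)C(C)(C)C[C@H](O[Si](CC)(CC)CC)C1 | intermediate
22 | {(2E)-5-[(4R)-4-hydroxy-2,6,6-trimethylcyclohex-1-en-1-yl]-3-methylpent-2-en-4-yn-1-yl}triphenylphosphonium bromide | CC1=C(C#C/C(C)=C/C[P+](c2ccccc2)(c2ccccc2)c2ccccc2)C(C)(C)C[C@H](O)C1.[Br-] | intermediate
23 | (2E,4E,6E)-2,7-dimethylocta-2,4,6-trienedial | O=C/C(C)=C/C=C/C=C(C)/C=O | starting material
24 | ylide from 22 | CC1=C(C#C/C(C)=C/C=P(c2ccccc2)(c2ccccc2)c2ccccc2)C(C)(C)C[C@H](O)C1 | intermediate (not isolated)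
25 | (2E,4E,6E,8E,10E)-13-[(4R)-4-hydroxy-2,6,6-trimethylcyclohex-1-en-1-yl]-2,7,11-trimethyltrideca-2,4,6,8,10-pentaen-12-ynal | CC1=C(C#C/C(C)=C/C=C/C(C)=C/C=C/C=C(C)/C=O)C(C)(C)C[C@H](O)C1 | intermediate
26 | (2E,4E,6E,8E,10E)-13-[(4R)-4-hydroxy-2,6,6-trimethylcyclohex-1-en-1-yl]-2,7,11-trimethyltrideca-2,4,6,8,10-pentaen-12-yn-1-ol | CC1=C(C#C/C(C)=C/C=C/C(C)=C/C=C/C=C(C)/CO)C(C)(C)C[C@H](O)C1 | intermediate
27 | {(2E,4E,6E,8E,10E)-13-[(4R)-4-hydroxy-2,6,6-trimethylcyclohex-1-en-1-yl]-2,7,11-trimethyltrideca-2,4,6,8,10-pentaen-12-yn-1-yl}triphenylphosphonium bromide | CC1=C(C#C/C(C)=C/C=C/C(C)=C/C=C/C=C(C)/C[P+](c2ccccc2)(c2ccccc2)c2ccccc2)C(C)(C)C[C@H](O)C1.[Br-] | intermediate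
28 | ylide from 27 | CC1=C(C#C/C(C)=C/C=C/C(C)=C/C=C/C=C(C)/C=P(c2ccccc2)(c2ccccc2)c2ccccc2)C(C)(C)C[C@H](O)C1 | intermediate (not isolated)
29 | all-E (3S,5R,6S,3'R)-7',8'-didehydro-5,6-dihydro-β,β-carotene-3,5,6,3'-tetrol | CC1=C(C#C/C(C)=C/C=C/C(C)=C/C=C/C=C(C)/C=C/C=C(C)/C=C/[C@]2(O)C(C)(C)C[C@H](O)C[C@@]2(C)O)C(C)(C)C[C@H](O)C1 | target

## Step count and least certain steps

Total step count: 18. Longest linear sequence: 10 steps (1, 3–10, 18) from 1. The ring A branch is 8 steps (11–18) from 17, and step 2 is a one-step side branch.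

**Step 4 (key step, the one labelled as a proposed new method).**
- What may go wrong: hemiester formation at the hindered tertiary alcohol may be slow; the oxygen may add sluggishly or reversibly to the β-methyl arm; and the catalyst may discriminate poorly between the two arms, because both anchoring points (carbonyl and C6–O) lie on the mirror plane.
- Fallback, from 7 back to 12, using known reaction types only: mono-addition of Me2CuLi/Me3SiCl to 7 gives the racemic 4-alkynyl-4-hydroxy-3,5,5-trimethylcyclohexenone F1. Resolution of F1 on a chiral stationary phase gives the (4S)-enone F2. Hydroxyl-directed Weitz–Scheffer epoxidation of F2 (t-BuOOH, benzyltrimethylammonium hydroxide, THF, 0 °C) should place the epoxide cis to the C6–OH, giving epoxy ketone F3. Reductive opening of F3 at the α-carbon with SmI2 (THF/MeOH, −90 °C) gives 12. This route needs no boron and no new reaction, at the cost of a resolution.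

**Step 5.**
- What may go wrong: the organocopper or residual MeLi may attack boron; the propargylic C6–O(B) group may be lost by SN2' substitution to an allene; or the addition may stall because C1 becomes quaternary next to the fully substituted C6.
- Fallback, from 9 back to 12, with no boron present during C–C bond formation: NaBO3·4H2O cleaves the boronate of 9 to the diol enone F4. Me3Si-imidazole converts F4 to the bis(trimethylsilyl) ether F5. Me2CuLi/Me3SiCl then gives the saturated ketone F6. Citric acid in MeOH removes the two tertiary silyl ethers from F6 to give 12.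

**Step 7.**
- What may go wrong: loss of facial control if the diol binds boron without the axial C5 oxygen delivering the hydride; or acid-promoted dehydration or retro-aldol cleavage of the tertiary β-hydroxy ketone.
- Fallback, from 11 back to 13, setting C3 by inversion instead of delivery: LiBH(s-Bu)3 (THF, −78 °C) should attack boronate ketone 11 from the open equatorial direction and give the axial C3-epimeric alcohol F7. Mitsunobu inversion of F7 with 4-nitrobenzoic acid, PPh3 and diisopropyl azodicarboxylate gives the ester F8. K2CO3/MeOH followed by NaBO3·4H2O removes the ester and the boron from F8 to give 13.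

**Step 8.**
- What may go wrong: hydride addition across the conjugated enyne in the 1,4 sense (allene formation) or over-reduction; partial loss of the silyl ether; or incomplete reaction once three alkoxides are bound to aluminium.
- Fallback, from 13 back to 15: ruthenium-catalysed trans-hydrosilylation of 13 ([Cp*Ru(MeCN)3]PF6, (EtO)3SiH, CH2Cl2, 0 °C) gives the Z-vinylsilane F9. Protodesilylation of F9 with Bu4NF/CuI in THF gives the E-alkene and removes the primary silyl ether in the same operation, arriving at 15.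

**Step 18.**
- What may go wrong: Z/E mixtures at C11=C12; stereomutation of the C9'=C10' bond next to the triple bond if the isomerisation is forced; or decay of the long ylide 28 before it meets 16.
- Fallback, from 26 back to 29, by Horner–Wadsworth–Emmons olefination: Corey–Kim bromination of 26 (N-bromosuccinimide, Me2S, CH2Cl2, −20 °C), which is selective for the allylic alcohol, gives bromide F10. Michaelis–Becker reaction of F10 with NaP(O)(OEt)2 gives phosphonate F11. Deprotonation of F11 with NaN(SiMe3)2 (excess, THF, −78 °C) and addition of 16 should give the E C11=C12 bond directly and lead to 29.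

## Further compounds

F1 | step 4 | racemic 4-hydroxy-3,5,5-trimethyl-4-[(3E)-5-(tert-butyldimethylsilyloxy)-3-methylpent-3-en-1-ynyl]cyclohex-2-en-1-one | CC(C)(C)[Si](C)(C)OC/C=C(C)/C#CC1(O)C(C)(C)CC(=O)C=C1C
F2 | step 4 | (4S)-4-hydroxy-3,5,5-trimethyl-4-[(3E)-5-(tert-butyldimethylsilyloxy)-3-methylpent-3-en-1-ynyl]cyclohex-2-en-1-one | CC(C)(C)[Si](C)(C)OC/C=C(C)/C#C[C@]1(O)C(C)(C)CC(=O)C=C1C
F3 | step 4 | (1S,5R,6R)-5-hydroxy-4,4,6-trimethyl-5-[(3E)-5-(tert-butyldimethylsilyloxy)-3-methylpent-3-en-1-ynyl]-7-oxabicyclo[4.1.0]heptan-2-one (epoxide cis to the hydroxyl) | CC(C)(C)[Si](C)(C)OC/C=C(C)/C#C[C@]1(O)C(C)(C)CC(=O)[C@@H]2[C@@]1(C)O2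
F4 | step 5 | (4R,5R)-4,5-dihydroxy-3,5-dimethyl-4-[(3E)-5-(tert-butyldimethylsilyloxy)-3-methylpent-3-en-1-ynyl]cyclohex-2-en-1-one | CC(C)(C)[Si](C)(C)OC/C=C(C)/C#C[C@]1(O)C(C)=CC(=O)C[C@@]1(C)O
F5 | step 5 | (4R,5R)-3,5-dimethyl-4,5-bis(trimethylsilyloxy)-4-[(3E)-5-(tert-butyldimethylsilyloxy)-3-methylpent-3-en-1-ynyl]cyclohex-2-en-1-one | CC(C)(C)[Si](C)(C)OC/C=C(C)/C#C[C@]1(O[Si](C)(C)C)C(C)=CC(=O)C[C@@]1(C)O[Si](C)(C)C
F6 | step 5 | (3R,4R)-3,5,5-trimethyl-3,4-bis(trimethylsilyloxy)-4-[(3E)-5-(tert-butyldimethylsilyloxy)-3-methylpent-3-en-1-ynyl]cyclohexan-1-one | CC(C)(C)[Si](C)(C)OC/C=C(C)/C#C[C@]1(O[Si](C)(C)C)C(C)(C)CC(=O)C[C@@]1(C)O[Si](C)(C)C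
F7 | step 7 | (3aR,5R,7aR)-3a,7,7-trimethyl-2-phenyl-7a-[(3E)-5-(tert-butyldimethylsilyloxy)-3-methylpent-3-en-1-ynyl]hexahydro-1,3,2-benzodioxaborol-5-ol (C3 epimer series) | CC(C)(C)[Si](C)(C)OC/C=C(C)/C#C[C@]1(OB2c3ccccc3)C(C)(C)C[C@@H](O)C[C@@]1(C)O2
F8 | step 7 | (3aR,5S,7aR)-3a,7,7-trimethyl-2-phenyl-7a-[(3E)-5-(tert-butyldimethylsilyloxy)-3-methylpent-3-en-1-ynyl]hexahydro-1,3,2-benzodioxaborol-5-yl 4-nitrobenzoate | CC(C)(C)[Si](C)(C)OC/C=C(C)/C#C[C@]1(OB2c3ccccc3)C(C)(C)C[C@H](OC(=O)c3ccc(cc3)[N+](=O)[O-])C[C@@]1(C)O2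
F9 | step 8 | (1S,2R,4S)-2,6,6-trimethyl-1-[(1Z,3E)-5-(tert-butyldimethylsilyloxy)-3-methyl-2-(triethoxysilyl)penta-1,3-dienyl]cyclohexane-1,2,4-triol | CC(C)(C)[Si](C)(C)OC/C=C(C)/C(=C/[C@]1(O)C(C)(C)C[C@H](O)C[C@@]1(C)O)[Si](OCC)(OCC)OCC
F10 | step 18 | (1R)-4-[(3E,5E,7E,9E,11E)-13-bromo-3,7,12-trimethyltrideca-3,5,7,9,11-pentaen-1-ynyl]-3,5,5-trimethylcyclohex-3-en-1-ol | CC1=C(C#C/C(C)=C/C=C/C(C)=C/C=C/C=C(C)/CBr)C(C)(C)C[C@H](O)C1
F11 | step 18 | diethyl {(2E,4E,6E,8E,10E)-13-[(4R)-4-hydroxy-2,6,6-trimethylcyclohex-1-en-1-yl]-2,7,11-trimethyltrideca-2,4,6,8,10-pentaen-12-yn-1-yl}phosphonate | CC1=C(C#C/C(C)=C/C=C/C(C)=C/C=C/C=C(C)/CP(=O)(OCC)OCC)C(C)(C)C[C@H](O)C1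
A1 | alternative 1 | (1R,2R,4S)-1-[(3E)-5-hydroxy-3-methylpent-3-en-1-ynyl]-2,6,6-trimethyl-4-(triethylsilyloxy)cyclohexane-1,2-diol | OC/C=C(C)/C#C[C@]1(O)C(C)(C)C[C@H](O[Si](CC)(CC)CC)C[C@@]1(C)O
A2 | alternative 1 | (1S,2S,4S)-1-[(3E)-5-hydroxy-3-methylpent-3-en-1-ynyl]-2,6,6-trimethyl-4-(triethylsilyloxy)cyclohexane-1,2-diol (diol cis to the C3 oxygen) | OC/C=C(C)/C#C[C@@]1(O)C(C)(C)C[C@H](O[Si](CC)(CC)CC)C[C@]1(C)O
A3 | alternative 2 | (2E,4E)-5-[(1S,4S,6R)-4-hydroxy-2,2,6-trimethyl-7-oxabicyclo[4.1.0]heptan-1-yl]-3-methylpenta-2,4-dien-1-ol | OC/C=C(C)/C=C/[C@]1(O2)C(C)(C)C[C@H](O)C[C@]12C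
A4 | alternative 2 | (2E,4E)-3-methyl-5-[(1R,2R,4S)-1,2,4-trihydroxy-2,6,6-trimethylcyclohexyl]penta-2,4-dien-1-ol (trans-5,6-diol, C6 epimer of 15) | OC/C=C(C)/C=C/[C@@]1(O)C(C)(C)C[C@H](O)C[C@@]1(C)O
A5 | alternative 3 | (3E,5E,7E,9E,11E,13E,15E)-3,7,12,16-tetramethyloctadeca-3,5,7,9,11,13,15-heptaene-1,17-diyne | C#C/C(C)=C/C=C/C(C)=C/C=C/C=C(C)/C=C/C=C(C)/C#C
A6 | alternative 3 | (2R,4S)-2-hydroxy-2,6,6-trimethyl-4-(triethylsilyloxy)cyclohexan-1-one | CC1(C)C[C@H](O[Si](CC)(CC)CC)C[C@@](C)(O)C1=O
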